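**Retrosynthetic overview**
1. Target 9 ⇐ acetonide-protected (14S) allylic carbonate 7 by a stereoretentive 1,3-allylic transposition on the alkylidene lactone, which makes the C12–O bond and lets C14 set C12.
2. 7 ⇐ C4-epi-andrographolide 5 by masking the 3,18-diol and activating the C14 hydroxyl.
3. 5 ⇐ andrographolide-19-oic acid 3 by a light-driven decarboxylative hydroxymethylation (key step): the C4–C19 bond on the α face is cut and the C4–C18 bond is made on the β face, inverting the quaternary centre C4.
4. 3 ⇐ andrographolide 1, a cheap chiral-pool ent-labdane that supplies C3, C5, C9, C10 and C14, by primary-selective oxidation.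
5. No ring is built: rings A and B and the lactone are bought in 1, and the butenolide arises from the alkylidene lactone in the transposition.

Assumption: the SMILES is read literally as (3R,4S,5S,9R,10S,12R), so it has the andrographolide core but the opposite configuration at C4 (CH2OH anti to the C10 methyl) and a 12R carbinol. Labdane numbering is used; α is the face of the C10 methyl, β the opposite face, C19 is the α carbon on C4 and C18 the β carbon on C4.

**Route**

Step 1
Reactants: 1 andrographolide
Product: 3 andrographolide-19-oic acid, via aldehyde 2 (not isolated)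
Conditions: TEMPO (0.2 equiv), PhI(OAc)2 (2.5 equiv), MeCN/H2O 1:1, 0 °C to rt
Reagents that add atoms: water, O
Why: Nitroxyl/oxoammonium oxidation is kinetically selective for the primary alcohol and in water carries the aldehyde hydrate on to the acid, while the hindered C3 carbinol and the electron-poor allylic C14 carbinol react far more slowly; no stereocentre is touched.

Step 2
Reactants: 3 andrographolide-19-oic acid
Product: 5 C4-epi-andrographolide, via phthalimide ester 4 (not isolated)
Conditions: N-hydroxyphthalimide (1.1 equiv), iPrN=C=NiPr (1.1 equiv), DMAP (0.1 equiv), THF, rt; then solvent switch to MeCN/DMSO 4:1, (CH2O)n (20 equiv), PPh3 (3 equiv), Ir(ppy)3 [fac-tris(2-phenylpyridinato)iridium] (1 mol%), H2O (5 equiv), 450 nm LEDs, 35 °C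
Reagents that add atoms: formaldehyde (from paraformaldehyde), C=O; N-hydroxyphthalimide, O=C1c2ccccc2C(=O)N1O (only in intermediate 4)
Why: Proposed new method: electron transfer from photoexcited Ir(ppy)3 to the N-acyloxyphthalimide releases CO2 and a planar tertiary C4 radical; formaldehyde adds to it from the β face because the axial C10 methyl blocks the α face (the facial rule known from alkylations of 4-methyl-3-keto-decalin enolates); PPh3 captures the reversibly formed alkoxyl radical, the phosphoranyl radical is oxidised (by tetravalent iridium or by the next ester molecule in a chain) to an alkoxyphosphonium ion, and water hydrolyses it at phosphorus, so CH2OH on the β face replaces CO2 on the α face and C4 is inverted; the closest known reactions are the photoredox hydroxymethylation of alkyl iodides with formaldehyde/PPh3 and decarboxylative Giese additions of redox-active esters, neither shown for inverting a quaternary centre in this way.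

Step 3
Reactants: 5 C4-epi-andrographolide
Product: 7 acetonide methyl carbonate of C4-epi-andrographolide (3,18-O-isopropylidene; 14-O-CO2Me), via acetonide alcohol 6 (not isolated)
Conditions: Me2C(OMe)2, PPTS (cat.), acetone, rt; evaporate; then ClCO2Me, pyridine, CH2Cl2, 0 °C
Reagents that add atoms: 2,2-dimethoxypropane, COC(C)(C)OC; methyl chloroformate, COC(=O)Cl
Why: Acid-catalysed transacetalisation closes a 1,3-dioxane only on the trans-diequatorial 3,18-diol, which leaves the C14 hydroxyl as the single free alcohol for chloroformate acylation; no stereocentre changes.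

Step 4
Reactants: 7 acetonide methyl carbonate of C4-epi-andrographolide
Product: 9 target CNP0270153.3, via hydroxy acetonide 8 (not isolated)
Conditions: Pd(PPh3)4 (5 mol%), KHCO3 (2 equiv), CH2Cl2/H2O 9:1, rt; then AcOH/H2O 7:3, rt
Reagents that add atoms: water, O (delivered to C12 as hydrogencarbonate from KHCO3, [K+].OC(=O)[O-])
Why: Tsuji–Trost allylic substitution with double inversion: zerovalent palladium ionises the carbonate anti to the leaving group and hydrogencarbonate attacks the π-allyl complex anti to palladium at the exocyclic terminus C12 (distal to the inductively deactivated ring carbon C14, giving the conjugated endocyclic butenolide), so oxygen returns to the face it left and (14S) is transposed suprafacially to (12R); the hydrogen carbonate ester loses CO2 and aqueous acetic acid then removes the acetonide.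

**Compound list**

1 | andrographolide, (3R,4R,5S,9R,10S,12E,14S)-3,14,19-trihydroxy-ent-labda-8(17),12-dien-16,15-olide; CH2OH on C4 is α (axial, syn to the C10 methyl) | C=C1CC[C@@H]2[C@](C)(CO)[C@H](O)CC[C@@]2(C)[C@@H]1C/C=C1/C(=O)OC[C@H]1O | starting material
2 | andrographolide-19-al; as 1 but CHO in place of the α CH2OH on C4; formed in situ | C=C1CC[C@@H]2[C@](C)(C=O)[C@H](O)CC[C@@]2(C)[C@@H]1C/C=C1/C(=O)OC[C@H]1O | intermediate
3 | andrographolide-19-oic acid; as 1 but COOH in place of the α CH2OH on C4 | C=C1CC[C@@H]2[C@](C)(C(=O)O)[C@H](O)CC[C@@]2(C)[C@@H]1C/C=C1/C(=O)OC[C@H]1O | intermediate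
4 | N-acyloxyphthalimide (redox-active ester) of 3; formed in situ | C=C1CC[C@@H]2[C@](C)(C(=O)ON3C(=O)c4ccccc4C3=O)[C@H](O)CC[C@@]2(C)[C@@H]1C/C=C1/C(=O)OC[C@H]1O | intermediate
5 | C4-epi-andrographolide, (3R,4S,5S,9R,10S,12E,14S); CH2OH on C4 is β (equatorial, anti to the C10 methyl, trans to 3-OH), CH3 is α | C=C1CC[C@@H]2[C@@](C)(CO)[C@H](O)CC[C@@]2(C)[C@@H]1C/C=C1/C(=O)OC[C@H]1O | intermediate
6 | 3,18-O-isopropylidene-C4-epi-andrographolide (free 14S hydroxyl); formed in situ | C=C1CC[C@@H]2[C@@]3(C)COC(C)(C)O[C@@H]3CC[C@@]2(C)[C@@H]1C/C=C1/C(=O)OC[C@H]1O | intermediate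
7 | 3,18-O-isopropylidene-14-O-methoxycarbonyl-C4-epi-andrographolide | C=C1CC[C@@H]2[C@@]3(C)COC(C)(C)O[C@@H]3CC[C@@]2(C)[C@@H]1C/C=C1/C(=O)OC[C@H]1OC(=O)OC | intermediate
8 | 3,18-O-isopropylidene derivative of the target, (12R)-12-hydroxy-13(14)-en-16,15-olide; formed in situ | C=C1CC[C@@H]2[C@@]3(C)COC(C)(C)O[C@@H]3CC[C@@]2(C)[C@@H]1C[C@@H](O)C1=CCOC1=O | intermediate
9 | CNP0270153.3, (3R,4S,5S,9R,10S,12R)-3,12,18-trihydroxy-ent-labda-8(17),13-dien-16,15-olide | C=C1CC[C@@H]2[C@@](C)(CO)[C@H](O)CC[C@@]2(C)[C@@H]1C[C@@H](O)C1=CCOC1=O | target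

**Step count and risks**

Total step count: 4 (four isolations; 2, 4, 6 and 8 are carried on without isolation). Longest linear sequence: 4 steps from 1.

The three steps most likely to fail:

Step 2 (the proposed new step). The risks are modest facial selectivity, hydrogen capture by the C4 radical before it meets formaldehyde, and addition of PPh3 to the alkylidene lactone. The minor α-face product is andrographolide 1 itself, so it can be separated and returned to step 1. Fallback with known two-electron chemistry, setting out from 1 and coming back at 5: 1 is converted (Me2C(OMe)2, PPTS) into 3,19-O-isopropylidene-andrographolide F1, silylated (TBDPSCl, imidazole, DMAP, DMF) to its 14-O-TBDPS ether F2, and freed from the acetonide (AcOH/H2O) to give 14-O-TBDPS-andrographolide F3. Jones oxidation (CrO3, H2SO4, acetone, 0 °C) of the 1,3-diol gives the β-keto acid 14-O-TBDPS-3-oxo-andrographolide-19-oic acid F4. Amine-mediated decarboxylative aldol addition to formaldehyde (Et3N, (CH2O)n, THF, rt) forms the C3–C4 enol regiospecifically and hydroxymethylates it anti to the C10 methyl, giving the ketol 14-O-TBDPS-3-oxo-C4-epi-andrographolide F5. NaBH4 (MeOH, −40 °C, axial hydride delivery) gives the equatorial 3α alcohol 14-O-TBDPS-C4-epi-andrographolide F6, and HF·pyridine (THF) removes the silyl group to give 5.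

Step 4. The risks are attack at C14 instead of C12, β-hydride elimination of the π-allyl complex to the 11,13-diene, and capture by methoxide. Attack at C14 with double inversion only returns alcohol 6, which can be recycled. Fallback, setting out from 6 (isolated after the first stage of step 3) and coming back at 8, with no new compound (F0): Ph3SiOReO3 (5 mol%), Et2O, −30 to 0 °C. The allyl perrhenate ester undergoes a chair [3,3] shift, which is suprafacial, so oxygen again arrives on the face it left (12R), driven by the more stable endocyclic butenolide. 8 is then deprotected as in step 4.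

Step 1. The risks are competing oxidation of the allylic C14 hydroxyl and stalling at the hindered aldehyde. Fallback, setting out from 1 and coming back at 3, with no new compound (F0): an aerobic copper/nitroxyl oxidation ([Cu(MeCN)4]OTf, 2,2'-bipyridine, TEMPO, N-methylimidazole, air, MeCN) works through a copper alkoxide, does not oxidise secondary alcohols, and stops at aldehyde 2, which is now isolated. A separate chlorite oxidation (NaClO2, NaH2PO4, 2-methyl-2-butene, t-BuOH/H2O) then gives 3.

**Further compounds**

F1 | step 2 | 3,19-O-isopropylidene-andrographolide | C=C1CC[C@@H]2[C@]3(C)COC(C)(C)O[C@@H]3CC[C@@]2(C)[C@@H]1C/C=C1/C(=O)OC[C@H]1O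
F2 | step 2 | 14-O-TBDPS-3,19-O-isopropylidene-andrographolide | C=C1CC[C@@H]2[C@]3(C)COC(C)(C)O[C@@H]3CC[C@@]2(C)[C@@H]1C/C=C1/C(=O)OC[C@H]1O[Si](c1ccccc1)(c1ccccc1)C(C)(C)C
F3 | step 2 | 14-O-TBDPS-andrographolide | C=C1CC[C@@H]2[C@](C)(CO)[C@H](O)CC[C@@]2(C)[C@@H]1C/C=C1/C(=O)OC[C@H]1O[Si](c1ccccc1)(c1ccccc1)C(C)(C)C
F4 | step 2 | 14-O-TBDPS-3-oxo-andrographolide-19-oic acid | C=C1CC[C@@H]2[C@](C)(C(=O)O)C(=O)CC[C@@]2(C)[C@@H]1C/C=C1/C(=O)OC[C@H]1O[Si](c1ccccc1)(c1ccccc1)C(C)(C)C
F5 | step 2 | 14-O-TBDPS-3-oxo-C4-epi-andrographolide (β CH2OH on C4) | C=C1CC[C@@H]2[C@@](C)(CO)C(=O)CC[C@@]2(C)[C@@H]1C/C=C1/C(=O)OC[C@H]1O[Si](c1ccccc1)(c1ccccc1)C(C)(C)C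
F6 | step 2 | 14-O-TBDPS-C4-epi-andrographolide | C=C1CC[C@@H]2[C@@](C)(CO)[C@H](O)CC[C@@]2(C)[C@@H]1C/C=C1/C(=O)OC[C@H]1O[Si](c1ccccc1)(c1ccccc1)C(C)(C)C
F0 | step 4 | none | none
F0 | step 1 | none | none
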